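A direct plan would build an open-chain aldehyde A1 that already carries both esters and two terminal alkynes, close the cyclohexane by an intramolecular carbonyl-ene reaction to A2, convert the homopropargylic alcohol of A2 into the α-methylene lactone A3 by palladium-catalysed cyclocarbonylation, and finish by ruthenium-catalysed addition of acetic acid to the second alkyne.
Its weakest steps would be:
- the propargylation that joins the chain, because a racemic propargylic bromide would have to set two stereocentres in a stereoconvergent indium reaction that has no close precedent;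
- the ene closure, because an α-ethynyl, β-acyloxy aldehyde would have to survive excess Me2AlCl without epimerisation or loss of the angelate;
- the cyclocarbonylation, because it would have to tell two terminal alkynes apart.

With elemane numbering (ring C5–C10; lactone C6–O–C12–C11–C7; acetoxyvinyl C1=C2 and methyl on C10; isopropenyl C4 on C5), the route rests on the C5–C10 bond as the bond formed by a Claisen rearrangement, because C1(=O)–C10–C5–C4=C3 is a γ,δ-unsaturated aldehyde. An (E)-vinyl iodide carrying C8/C9 and an (E)-allylic alcohol carrying C6 are joined by copper and rearranged in the same flask. This sets the quaternary C10 and C5 and leaves an open chain. One organochromium step then closes the cyclohexane (C6–C7) and the lactone together. No propargylation, no ene closure of an epimerisable aldehyde and no choice between two alkynes remain.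

Key step: step 6

Remark: 1, 3, 7, 8, 15 and 22 are taken as commercial; 7 is used as its aqueous solution.

Step 1
Reactants: 1 (2E)-3-iodo-2-methylprop-2-en-1-ol
Product: 2 (2E)-3-iodo-2-methylprop-2-enal
Conditions: MnO2 (15 equiv), CH2Cl2, rt; filtered solution used directly
Reagents that add atoms: none
Why: Allylic oxidation on MnO2 stops at the aldehyde and keeps the E geometry of the vinyl iodide.

Step 2
Reactants: 2 (2E)-3-iodo-2-methylprop-2-enal; 3 3-(methoxymethoxy)prop-1-ene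
Product: 5 (1E,3R,4R)-1-iodo-4-(methoxymethoxy)-2-methylhexa-1,5-dien-3-ol, via allylborane 4 (not isolated)
Conditions: 3, s-BuLi, THF, −78 °C; (−)-Ipc2BOMe; BF3·OEt2; then 2, −78 °C; HOCH2CH2NH2 work-up
Reagents that add atoms: none
Why: Asymmetric γ-alkoxyallylboration (Brown type): the (Z)-γ-alkoxyallylborane adds through a chair Zimmerman–Traxler transition state, so C8 and C9 form syn, and the isopinocampheyl groups derived from (+)-α-pinene should select the aldehyde face that gives the (3R,4R) isomer.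

Step 3
Reactants: 5 (1E,3R,4R)-1-iodo-4-(methoxymethoxy)-2-methylhexa-1,5-dien-3-ol
Product: 6 tert-butyl{[(1E,3R,4R)-1-iodo-4-(methoxymethoxy)-2-methylhexa-1,5-dien-3-yl]oxy}dimethylsilane
Conditions: TBSOTf, 2,6-lutidine, CH2Cl2, −78 to 0 °C
Reagents that add atoms: tert-butyldimethylsilyl trifluoromethanesulfonate, CC(C)(C)[Si](C)(C)OS(=O)(=O)C(F)(F)F
Why: Silylation of the hindered allylic alcohol with the silyl triflate masks the hydroxyl that would otherwise compete in the copper-mediated O-vinylation, and leaves the C8 and C9 oxygens differently protected for the end game.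

Step 4
Reactants: 7 2,2-dimethoxyacetaldehyde; 8 ethyl 2-(triphenyl-λ5-phosphanylidene)propanoate
Product: 9 ethyl (2E)-4,4-dimethoxy-2-methylbut-2-enoate
Conditions: CH2Cl2, rt
Reagents that add atoms: none
Why: Wittig olefination with a stabilised ylide gives the E trisubstituted enoate and tolerates the water that comes with the aldehyde.

Step 5
Reactants: 9 ethyl (2E)-4,4-dimethoxy-2-methylbut-2-enoate
Product: 10 (2E)-4,4-dimethoxy-2-methylbut-2-en-1-ol
Conditions: i-Bu2AlH (2.2 equiv), CH2Cl2, −78 °C; aq. KNaC4H4O6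
Reagents that add atoms: none
Why: Hydride 1,2-reduction of the enoate gives the allylic alcohol without touching the acetal or the alkene geometry.

Step 6
Reactants: 6 tert-butyl{[(1E,3R,4R)-1-iodo-4-(methoxymethoxy)-2-methylhexa-1,5-dien-3-yl]oxy}dimethylsilane; 10 (2E)-4,4-dimethoxy-2-methylbut-2-en-1-ol
Product: 12 (2S,3R,4R)-3-[(tert-butyldimethylsilyl)oxy]-2-[(2S)-1,1-dimethoxy-3-methylbut-3-en-2-yl]-4-(methoxymethoxy)-2-methylhex-5-enal, via allyl vinyl ether 11 (not isolated)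
Conditions: CuI (10 mol %), 3,4,7,8-tetramethyl-1,10-phenanthroline (20 mol %), Cs2CO3, 10 (2 equiv), toluene, 80 °C; then o-xylene, 140 °C
Reagents that add atoms: none
Why: Monovalent copper with the phenanthroline ligand couples the vinyl iodide of 6 with alcohol 10 with retention of the E geometry, and the allyl vinyl ether 11 then undergoes a thermal [3,3]-sigmatropic (Claisen) rearrangement that forms the C5–C10 bond, moves the allyl double bond into the isopropenyl group and turns C1 into the aldehyde. The closest known reaction type is the copper-catalysed O-vinylation of allylic alcohols with vinyl iodides run in tandem with Claisen rearrangement, which accepts 2,2-disubstituted vinyl iodides and delivers quaternary carbons. No ring is closed, since the six-membered chair exists only in the transition state. Because both alkenes are E, the chair places C9 and C6 equatorial and the C10 methyl and the C5 hydrogen axial, which fixes the relative configuration of the quaternary C10 and of C5 (C1 and the isopropenyl group trans, as later required on the ring). The absolute sense is controlled by the C9 stereocentre: the allyl terminus should attack the face of C10 anti to the C8 chain, with the C9–O bond in the inside position and the C9–H turned towards the geminal methyl. The step needs this facial selectivity, and it needs the Claisen path to outrun a Cope rearrangement of the 1,5-diene C1=C10–C9–C8–C7=C, which the enol ether oxygen should secure by lowering the barrier of the oxygen-containing shift.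

Step 7
Reactants: 12 (2S,3R,4R)-3-[(tert-butyldimethylsilyl)oxy]-2-[(2S)-1,1-dimethoxy-3-methylbut-3-en-2-yl]-4-(methoxymethoxy)-2-methylhex-5-enal
Product: 13 (3R,4R,5R)-4-[(tert-butyldimethylsilyl)oxy]-5-[(2S)-1,1-dimethoxy-3-methylbut-3-en-2-yl]-3-(methoxymethoxy)-5-methylhept-1-en-6-yne
Conditions: dimethyl (1-diazo-2-oxopropyl)phosphonate, K2CO3, MeOH, 0 °C to rt
Reagents that add atoms: Ohira–Bestmann reagent, CC(=O)C(=[N+]=[N-])P(=O)(OC)OC
Why: Ohira–Bestmann (Seyferth–Gilbert) homologation of the non-enolisable α-quaternary aldehyde adds C2 and gives the terminal alkyne without touching a stereocentre (the C10 descriptor changes only through the priority rules).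

Step 8
Reactants: 13 (3R,4R,5R)-4-[(tert-butyldimethylsilyl)oxy]-5-[(2S)-1,1-dimethoxy-3-methylbut-3-en-2-yl]-3-(methoxymethoxy)-5-methylhept-1-en-6-yne
Product: 14 (1Z,3S,4R,5R)-4-[(tert-butyldimethylsilyl)oxy]-3-[(2S)-1,1-dimethoxy-3-methylbut-3-en-2-yl]-5-(methoxymethoxy)-3-methylhepta-1,6-dien-1-yl acetate
Conditions: Ru(2-methylallyl)2(dppb) (5 mol %), AcOH (2 equiv), toluene, 65 °C
Reagents that add atoms: acetic acid, CC(=O)O
Why: Ruthenium-vinylidene-mediated anti-Markovnikov addition of the carboxylic acid to the terminal alkyne gives the Z enol acetate, and it is placed here because a free alkyne would enter enyne metathesis in the next step.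

Step 9
Reactants: 14 (1Z,3S,4R,5R)-4-[(tert-butyldimethylsilyl)oxy]-3-[(2S)-1,1-dimethoxy-3-methylbut-3-en-2-yl]-5-(methoxymethoxy)-3-methylhepta-1,6-dien-1-yl acetate; 15 methyl 2-(bromomethyl)prop-2-enoate
Product: 16 methyl (2Z,4R,5R,6S,7S)-6-[(Z)-2-acetoxyethenyl]-2-(bromomethyl)-5-[(tert-butyldimethylsilyl)oxy]-8,8-dimethoxy-4-(methoxymethoxy)-6-methyl-7-(prop-1-en-2-yl)oct-2-enoate
Conditions: Hoveyda–Grubbs second-generation catalyst (10 mol %), 15 (5 equiv), CH2Cl2, 40 °C
Reagents that add atoms: none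
Why: Olefin cross-metathesis of the only monosubstituted alkene with the 1,1-disubstituted acrylate installs C11–C13 as a 2-(bromomethyl)enoate, while the isopropenyl group and the enol acetate next to the quaternary carbon should be too hindered to react.

Step 10
Reactants: 16 methyl (2Z,4R,5R,6S,7S)-6-[(Z)-2-acetoxyethenyl]-2-(bromomethyl)-5-[(tert-butyldimethylsilyl)oxy]-8,8-dimethoxy-4-(methoxymethoxy)-6-methyl-7-(prop-1-en-2-yl)oct-2-enoate
Product: 17 methyl (2Z,4R,5R,6S,7S)-6-[(Z)-2-acetoxyethenyl]-2-(bromomethyl)-5-[(tert-butyldimethylsilyl)oxy]-4-(methoxymethoxy)-6-methyl-8-oxo-7-(prop-1-en-2-yl)oct-2-enoate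
Conditions: (CO2H)2 on wet SiO2, CH2Cl2, rt; used crude at once
Reagents that add atoms: water, O
Why: Mild heterogeneous acid hydrolysis of the dimethyl acetal frees the C6 aldehyde under base-free conditions, so the α-branched β,γ-unsaturated aldehyde should neither epimerise nor move into conjugation, and the ethers and esters should remain.

Step 11
Reactants: 17 methyl (2Z,4R,5R,6S,7S)-6-[(Z)-2-acetoxyethenyl]-2-(bromomethyl)-5-[(tert-butyldimethylsilyl)oxy]-4-(methoxymethoxy)-6-methyl-8-oxo-7-(prop-1-en-2-yl)oct-2-enoate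
Product: 19 (Z)-2-[(3aS,4R,5R,6S,7S,7aR)-5-[(tert-butyldimethylsilyl)oxy]-4-(methoxymethoxy)-6-methyl-3-methylidene-2-oxo-7-(prop-1-en-2-yl)octahydro-1-benzofuran-6-yl]ethenyl acetate, via hydroxy ester 18 (not isolated)
Conditions: CrCl2 (5 equiv), THF, 0 °C to rt; aq. NH4Cl; then PPTS (cat.), toluene, 50 °C
Reagents that add atoms: none
Why: Nozaki–Hiyama–Kishi-type intramolecular 2-(alkoxycarbonyl)allylation, in which CrCl2 converts the allylic bromide into an allylchromium species of trivalent chromium whose alkene isomers interconvert and which adds through C7 to the aldehyde in a chair-like cyclic transition state fused trans to the forming cyclohexane chair; the axial C10 methyl excludes an axial C6–O bond and the ester-bearing allyl unit sits equatorial, so that C6–OH and C7–C11 should form trans and hydroxy ester 18 then closes to the trans-fused α-methylene lactone.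

Step 12
Reactants: 19 (Z)-2-[(3aS,4R,5R,6S,7S,7aR)-5-[(tert-butyldimethylsilyl)oxy]-4-(methoxymethoxy)-6-methyl-3-methylidene-2-oxo-7-(prop-1-en-2-yl)octahydro-1-benzofuran-6-yl]ethenyl acetate
Product: 21 (Z)-2-[(3aR,4R,5R,6S,7S,7aR)-5-[(tert-butyldimethylsilyl)oxy]-4-hydroxy-6-methyl-3-methylidene-2-oxo-7-(prop-1-en-2-yl)octahydro-1-benzofuran-6-yl]ethenyl acetate, via bromomethyl ether 20 (not isolated)
Conditions: Me2BBr (3 equiv), CH2Cl2, −78 °C; then THF–sat. aq. NaHCO3
Reagents that add atoms: none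
Why: The bromoborane cleaves the methoxymethyl acetal at low temperature through the bromomethyl ether, which hydrolyses on work-up, while the silyl ether, the lactone and the enol acetate should survive (the 3a descriptor changes only through the priority rules).

Step 13
Reactants: 21 (Z)-2-[(3aR,4R,5R,6S,7S,7aR)-5-[(tert-butyldimethylsilyl)oxy]-4-hydroxy-6-methyl-3-methylidene-2-oxo-7-(prop-1-en-2-yl)octahydro-1-benzofuran-6-yl]ethenyl acetate; 22 (2Z)-2-methylbut-2-enoic acid (angelic acid)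
Product: 24 (3aS,4R,5R,6S,7S,7aR)-6-[(Z)-2-acetoxyethenyl]-5-[(tert-butyldimethylsilyl)oxy]-6-methyl-3-methylidene-2-oxo-7-(prop-1-en-2-yl)octahydro-1-benzofuran-4-yl (2Z)-2-methylbut-2-enoate, via mixed anhydride 23 (not isolated)
Conditions: 22, 2,4,6-trichlorobenzoyl chloride, Et3N, toluene, rt; then 21, 75 °C (no DMAP)
Reagents that add atoms: none
Why: Yamaguchi esterification through the mixed anhydride without a nucleophilic catalyst acylates the only free hydroxyl (C8) and keeps the Z geometry of the angelate.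

Step 14
Reactants: 24 (3aS,4R,5R,6S,7S,7aR)-6-[(Z)-2-acetoxyethenyl]-5-[(tert-butyldimethylsilyl)oxy]-6-methyl-3-methylidene-2-oxo-7-(prop-1-en-2-yl)octahydro-1-benzofuran-4-yl (2Z)-2-methylbut-2-enoate
Product: 25 (3aS,4R,5R,6S,7S,7aR)-6-[(Z)-2-acetoxyethenyl]-5-hydroxy-6-methyl-3-methylidene-2-oxo-7-(prop-1-en-2-yl)octahydro-1-benzofuran-4-yl (2Z)-2-methylbut-2-enoate
Conditions: HF·pyridine, pyridine–THF, 0 °C to rt
Reagents that add atoms: none
Why: Buffered fluoride desilylation frees the C9 hydroxyl under mildly acidic conditions, under which neither the enol acetate nor the angelate should cleave or migrate.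

Step 15
Reactants: 25 (3aS,4R,5R,6S,7S,7aR)-6-[(Z)-2-acetoxyethenyl]-5-hydroxy-6-methyl-3-methylidene-2-oxo-7-(prop-1-en-2-yl)octahydro-1-benzofuran-4-yl (2Z)-2-methylbut-2-enoate
Product: 26 (3aS,4R,5R,6S,7S,7aR)-5-acetoxy-6-[(Z)-2-acetoxyethenyl]-6-methyl-3-methylidene-2-oxo-7-(prop-1-en-2-yl)octahydro-1-benzofuran-4-yl (2Z)-2-methylbut-2-enoate (CNP0582479.1)
Conditions: Ac2O, DMAP (cat.), pyridine, CH2Cl2, rt
Reagents that add atoms: acetic anhydride, CC(=O)OC(C)=O
Why: DMAP-catalysed acetylation of the remaining hindered secondary alcohol completes the target.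

**Compound list**
1 | (2E)-3-iodo-2-methylprop-2-en-1-ol | OC/C(C)=C/I | starting material
2 | (2E)-3-iodo-2-methylprop-2-enal | O=C/C(C)=C/I | intermediate
3 | 3-(methoxymethoxy)prop-1-ene (allyl methoxymethyl ether) | C=CCOCOC | starting material
4 | [(2Z)-3-(methoxymethoxy)prop-2-en-1-yl]bis[(1R,2S,3R,5R)-2,6,6-trimethylbicyclo[3.1.1]heptan-3-yl]borane | COCO/C=C\CB([C@@H]1C[C@@H]2C[C@H]([C@H]1C)C2(C)C)[C@@H]1C[C@@H]2C[C@H]([C@H]1C)C2(C)C | intermediate
5 | (1E,3R,4R)-1-iodo-4-(methoxymethoxy)-2-methylhexa-1,5-dien-3-ol | C=C[C@@H](OCOC)[C@H](O)/C(C)=C/I | intermediate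
6 | tert-butyl{[(1E,3R,4R)-1-iodo-4-(methoxymethoxy)-2-methylhexa-1,5-dien-3-yl]oxy}dimethylsilane | C=C[C@@H](OCOC)[C@H](O[Si](C)(C)C(C)(C)C)/C(C)=C/I | intermediate
7 | 2,2-dimethoxyacetaldehyde | COC(OC)C=O | starting material
8 | ethyl 2-(triphenyl-λ5-phosphanylidene)propanoate | CCOC(=O)C(C)=P(c1ccccc1)(c1ccccc1)c1ccccc1 | starting material
9 | ethyl (2E)-4,4-dimethoxy-2-methylbut-2-enoate | CCOC(=O)/C(C)=C/C(OC)OC | intermediate
10 | (2E)-4,4-dimethoxy-2-methylbut-2-en-1-ol | OC/C(C)=C/C(OC)OC | intermediate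
11 | tert-butyl{[(1E,3R,4R)-1-{[(2E)-4,4-dimethoxy-2-methylbut-2-en-1-yl]oxy}-4-(methoxymethoxy)-2-methylhexa-1,5-dien-3-yl]oxy}dimethylsilane | C=C[C@@H](OCOC)[C@H](O[Si](C)(C)C(C)(C)C)/C(C)=C/OC/C(C)=C/C(OC)OC | intermediate
12 | (2S,3R,4R)-3-[(tert-butyldimethylsilyl)oxy]-2-[(2S)-1,1-dimethoxy-3-methylbut-3-en-2-yl]-4-(methoxymethoxy)-2-methylhex-5-enal | C=C[C@@H](OCOC)[C@H](O[Si](C)(C)C(C)(C)C)[C@@](C)(C=O)[C@@H](C(OC)OC)C(=C)C | intermediate
13 | (3R,4R,5R)-4-[(tert-butyldimethylsilyl)oxy]-5-[(2S)-1,1-dimethoxy-3-methylbut-3-en-2-yl]-3-(methoxymethoxy)-5-methylhept-1-en-6-yne | C=C[C@@H](OCOC)[C@H](O[Si](C)(C)C(C)(C)C)[C@@](C)(C#C)[C@@H](C(OC)OC)C(=C)C | intermediate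
14 | (1Z,3S,4R,5R)-4-[(tert-butyldimethylsilyl)oxy]-3-[(2S)-1,1-dimethoxy-3-methylbut-3-en-2-yl]-5-(methoxymethoxy)-3-methylhepta-1,6-dien-1-yl acetate | C=C[C@@H](OCOC)[C@H](O[Si](C)(C)C(C)(C)C)[C@@](C)(/C=C\OC(C)=O)[C@@H](C(OC)OC)C(=C)C | intermediate
15 | methyl 2-(bromomethyl)prop-2-enoate | C=C(CBr)C(=O)OC | starting material
16 | methyl (2Z,4R,5R,6S,7S)-6-[(Z)-2-acetoxyethenyl]-2-(bromomethyl)-5-[(tert-butyldimethylsilyl)oxy]-8,8-dimethoxy-4-(methoxymethoxy)-6-methyl-7-(prop-1-en-2-yl)oct-2-enoate | COC(=O)/C(CBr)=C/[C@@H](OCOC)[C@H](O[Si](C)(C)C(C)(C)C)[C@@](C)(/C=C\OC(C)=O)[C@@H](C(OC)OC)C(=C)C | intermediate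
17 | methyl (2Z,4R,5R,6S,7S)-6-[(Z)-2-acetoxyethenyl]-2-(bromomethyl)-5-[(tert-butyldimethylsilyl)oxy]-4-(methoxymethoxy)-6-methyl-8-oxo-7-(prop-1-en-2-yl)oct-2-enoate | COC(=O)/C(CBr)=C/[C@@H](OCOC)[C@H](O[Si](C)(C)C(C)(C)C)[C@@](C)(/C=C\OC(C)=O)[C@@H](C=O)C(=C)C | intermediate
18 | methyl 2-[(1S,2R,3R,4S,5S,6R)-4-[(Z)-2-acetoxyethenyl]-3-[(tert-butyldimethylsilyl)oxy]-6-hydroxy-2-(methoxymethoxy)-4-methyl-5-(prop-1-en-2-yl)cyclohexyl]prop-2-enoate (formed as its chromium alkoxide) | O[C@H]1[C@H](C(=C)C(=O)OC)[C@@H](OCOC)[C@H](O[Si](C)(C)C(C)(C)C)[C@@](C)(/C=C\OC(C)=O)[C@@H]1C(=C)C | intermediate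
19 | (Z)-2-[(3aS,4R,5R,6S,7S,7aR)-5-[(tert-butyldimethylsilyl)oxy]-4-(methoxymethoxy)-6-methyl-3-methylidene-2-oxo-7-(prop-1-en-2-yl)octahydro-1-benzofuran-6-yl]ethenyl acetate | C=C1C(=O)O[C@H]2[C@H]1[C@@H](OCOC)[C@H](O[Si](C)(C)C(C)(C)C)[C@@](C)(/C=C\OC(C)=O)[C@@H]2C(=C)C | intermediate
20 | (Z)-2-[(3aS,4R,5R,6S,7S,7aR)-4-(bromomethoxy)-5-[(tert-butyldimethylsilyl)oxy]-6-methyl-3-methylidene-2-oxo-7-(prop-1-en-2-yl)octahydro-1-benzofuran-6-yl]ethenyl acetate | C=C1C(=O)O[C@H]2[C@H]1[C@@H](OCBr)[C@H](O[Si](C)(C)C(C)(C)C)[C@@](C)(/C=C\OC(C)=O)[C@@H]2C(=C)C | intermediate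
21 | (Z)-2-[(3aR,4R,5R,6S,7S,7aR)-5-[(tert-butyldimethylsilyl)oxy]-4-hydroxy-6-methyl-3-methylidene-2-oxo-7-(prop-1-en-2-yl)octahydro-1-benzofuran-6-yl]ethenyl acetate | C=C1C(=O)O[C@H]2[C@H]1[C@@H](O)[C@H](O[Si](C)(C)C(C)(C)C)[C@@](C)(/C=C\OC(C)=O)[C@@H]2C(=C)C | intermediate
22 | (2Z)-2-methylbut-2-enoic acid (angelic acid) | C/C=C(/C)C(=O)O | starting material
23 | (2Z)-2-methylbut-2-enoic 2,4,6-trichlorobenzoic anhydride | C/C=C(/C)C(=O)OC(=O)c1c(Cl)cc(Cl)cc1Cl | intermediate
24 | (3aS,4R,5R,6S,7S,7aR)-6-[(Z)-2-acetoxyethenyl]-5-[(tert-butyldimethylsilyl)oxy]-6-methyl-3-methylidene-2-oxo-7-(prop-1-en-2-yl)octahydro-1-benzofuran-4-yl (2Z)-2-methylbut-2-enoate | C=C1C(=O)O[C@H]2[C@H]1[C@@H](OC(=O)/C(C)=C\C)[C@H](O[Si](C)(C)C(C)(C)C)[C@@](C)(/C=C\OC(C)=O)[C@@H]2C(=C)C | intermediate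
25 | (3aS,4R,5R,6S,7S,7aR)-6-[(Z)-2-acetoxyethenyl]-5-hydroxy-6-methyl-3-methylidene-2-oxo-7-(prop-1-en-2-yl)octahydro-1-benzofuran-4-yl (2Z)-2-methylbut-2-enoate | C=C1C(=O)O[C@H]2[C@H]1[C@@H](OC(=O)/C(C)=C\C)[C@H](O)[C@@](C)(/C=C\OC(C)=O)[C@@H]2C(=C)C | intermediate
26 | (3aS,4R,5R,6S,7S,7aR)-5-acetoxy-6-[(Z)-2-acetoxyethenyl]-6-methyl-3-methylidene-2-oxo-7-(prop-1-en-2-yl)octahydro-1-benzofuran-4-yl (2Z)-2-methylbut-2-enoate | C=C1C(=O)O[C@H]2[C@H]1[C@@H](OC(=O)/C(C)=C\C)[C@H](OC(C)=O)[C@@](C)(/C=C\OC(C)=O)[C@@H]2C(=C)C | target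

**Step count and risks**
Total: 15 steps. Longest linear sequence: 13 steps (1 → 2 → 5 → 6 → 12 → 13 → 14 → 16 → 17 → 19 → 21 → 24 → 25 → 26); steps 4 and 5 make the side fragment 10.

Steps most likely to fail:

1. Step 6. The C9 silyloxy centre may not control the face of C10 well enough, or a Cope shift of the 1,5-diene may compete at 140 °C. The fallback moves the control to a carbinol centre and a chirality transfer. It sets out from 6 and comes back at 13. Iodine–lithium exchange on 6 (t-BuLi) and trapping with formaldehyde would give the allylic alcohol F1, which would be converted into the allylic mesylate F2. The chiral alcohol F3 would be made from 7 and 2-bromopropene by a catalytic asymmetric Nozaki–Hiyama–Kishi alkenylation (CrCl2 and NiCl2 as catalysts, Mn, chiral sulfonamide ligand). Its sodium alkoxide would displace the mesylate to give the bis-allylic ether F4. n-BuLi at −78 °C would then bring about a [2,3]-Wittig rearrangement to the dienol F5, with transfer of chirality to the carbinol carbon. KH with 18-crown-6 would drive the anionic oxy-Cope rearrangement through the chair with the oxido group equatorial, and PhNTf2 would trap the enolate as the enol triflate F6. LiN(i-Pr)2 would eliminate triflate to give alkyne 13.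

2. Step 9. The cross-metathesis between the hindered allylic ether alkene and the 1,1-disubstituted acrylate may stall before the catalyst decomposes. The fallback uses a more reactive partner and a radical ring closure. It sets out from 14 and comes back at 19. Cross-metathesis of 14 with methyl acrylate would give the enoate F7, and acetal hydrolysis as in step 10 would give the aldehyde F8. SmI2 in THF–MeOH would then effect a 6-exo ketyl–olefin cyclisation, which is anti-selective, and the samarium enolate would be trapped in the flask with formaldehyde; lactonisation would give the hydroxymethyl lactone F9. Mesylation to the mesylate F10 and elimination with DBU would give 19.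

3. Step 11. The allylchromium may react through the cis-fused bicyclic transition state and give the cis ring fusion, or the selectivity may be low. The fallback replaces the closed transition state by an open one. It sets out from 14 and comes back at 18. Cross-metathesis of 14 with methyl 2-[(trimethylsilyl)methyl]prop-2-enoate would give the allylsilane F11, and acetal hydrolysis would give the silyl aldehyde F12. BF3·OEt2 at −78 °C would then effect an intramolecular Hosomi–Sakurai reaction through an antiperiplanar transition state to hydroxy ester 18, which lactonises as before.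

**Further compounds**
F1 | step 6 | (2E,4R,5R)-4-[(tert-butyldimethylsilyl)oxy]-5-(methoxymethoxy)-3-methylhepta-2,6-dien-1-ol | C=C[C@@H](OCOC)[C@H](O[Si](C)(C)C(C)(C)C)/C(C)=C/CO
F2 | step 6 | (2E,4R,5R)-4-[(tert-butyldimethylsilyl)oxy]-5-(methoxymethoxy)-3-methylhepta-2,6-dien-1-yl methanesulfonate | C=C[C@@H](OCOC)[C@H](O[Si](C)(C)C(C)(C)C)/C(C)=C/COS(C)(=O)=O
F3 | step 6 | (2S)-1,1-dimethoxy-3-methylbut-3-en-2-ol | COC(OC)[C@@H](O)C(C)=C
F4 | step 6 | tert-butyl{[(2E,4R,5R)-1-{[(2S)-1,1-dimethoxy-3-methylbut-3-en-2-yl]oxy}-5-(methoxymethoxy)-3-methylhepta-2,6-dien-4-yl]oxy}dimethylsilane | C=C[C@@H](OCOC)[C@H](O[Si](C)(C)C(C)(C)C)/C(C)=C/CO[C@H](C(OC)OC)C(C)=C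
F5 | step 6 | (3R,4R,5E,7S,9E)-4-[(tert-butyldimethylsilyl)oxy]-11,11-dimethoxy-3-(methoxymethoxy)-5,9-dimethylundeca-1,5,9-trien-7-ol | C=C[C@@H](OCOC)[C@H](O[Si](C)(C)C(C)(C)C)/C(C)=C/[C@@H](O)C/C(C)=C/C(OC)OC
F6 | step 6 | (1E,3S,4R,5R)-4-[(tert-butyldimethylsilyl)oxy]-3-[(2S)-1,1-dimethoxy-3-methylbut-3-en-2-yl]-5-(methoxymethoxy)-3-methylhepta-1,6-dien-1-yl trifluoromethanesulfonate | C=C[C@@H](OCOC)[C@H](O[Si](C)(C)C(C)(C)C)[C@@](C)(/C=C/OS(=O)(=O)C(F)(F)F)[C@@H](C(OC)OC)C(=C)C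
F7 | step 9 | methyl (2E,4R,5R,6S,7S)-6-[(Z)-2-acetoxyethenyl]-5-[(tert-butyldimethylsilyl)oxy]-8,8-dimethoxy-4-(methoxymethoxy)-6-methyl-7-(prop-1-en-2-yl)oct-2-enoate | COC(=O)/C=C/[C@@H](OCOC)[C@H](O[Si](C)(C)C(C)(C)C)[C@@](C)(/C=C\OC(C)=O)[C@@H](C(OC)OC)C(=C)C
F8 | step 9 | methyl (2E,4R,5R,6S,7S)-6-[(Z)-2-acetoxyethenyl]-5-[(tert-butyldimethylsilyl)oxy]-4-(methoxymethoxy)-6-methyl-8-oxo-7-(prop-1-en-2-yl)oct-2-enoate | COC(=O)/C=C/[C@@H](OCOC)[C@H](O[Si](C)(C)C(C)(C)C)[C@@](C)(/C=C\OC(C)=O)[C@@H](C=O)C(=C)C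
F9 | step 9 | (Z)-2-[(3aS,4R,5R,6S,7S,7aR)-5-[(tert-butyldimethylsilyl)oxy]-3-(hydroxymethyl)-4-(methoxymethoxy)-6-methyl-2-oxo-7-(prop-1-en-2-yl)octahydro-1-benzofuran-6-yl]ethenyl acetate (both C3 epimers) | OCC1C(=O)O[C@H]2[C@H]1[C@@H](OCOC)[C@H](O[Si](C)(C)C(C)(C)C)[C@@](C)(/C=C\OC(C)=O)[C@@H]2C(=C)C
F10 | step 9 | (Z)-2-[(3aS,4R,5R,6S,7S,7aR)-5-[(tert-butyldimethylsilyl)oxy]-3-[(methanesulfonyloxy)methyl]-4-(methoxymethoxy)-6-methyl-2-oxo-7-(prop-1-en-2-yl)octahydro-1-benzofuran-6-yl]ethenyl acetate (both C3 epimers) | CS(=O)(=O)OCC1C(=O)O[C@H]2[C@H]1[C@@H](OCOC)[C@H](O[Si](C)(C)C(C)(C)C)[C@@](C)(/C=C\OC(C)=O)[C@@H]2C(=C)C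
F11 | step 11 | methyl (2Z,4R,5R,6S,7S)-6-[(Z)-2-acetoxyethenyl]-5-[(tert-butyldimethylsilyl)oxy]-8,8-dimethoxy-4-(methoxymethoxy)-6-methyl-7-(prop-1-en-2-yl)-2-[(trimethylsilyl)methyl]oct-2-enoate | COC(=O)/C(C[Si](C)(C)C)=C/[C@@H](OCOC)[C@H](O[Si](C)(C)C(C)(C)C)[C@@](C)(/C=C\OC(C)=O)[C@@H](C(OC)OC)C(=C)C
F12 | step 11 | methyl (2Z,4R,5R,6S,7S)-6-[(Z)-2-acetoxyethenyl]-5-[(tert-butyldimethylsilyl)oxy]-4-(methoxymethoxy)-6-methyl-8-oxo-7-(prop-1-en-2-yl)-2-[(trimethylsilyl)methyl]oct-2-enoate | COC(=O)/C(C[Si](C)(C)C)=C/[C@@H](OCOC)[C@H](O[Si](C)(C)C(C)(C)C)[C@@](C)(/C=C\OC(C)=O)[C@@H](C=O)C(=C)C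
A1 | direct plan | (3R,4R,5R,6R)-5-acetoxy-6-ethynyl-3-formyl-6,8-dimethylnon-7-en-1-yn-4-yl (2Z)-2-methylbut-2-enoate | O=C[C@H](C#C)[C@@H](OC(=O)/C(C)=C\C)[C@H](OC(C)=O)[C@@](C)(C#C)C=C(C)C
A2 | direct plan | (1R,2R,3R,4S,5R,6S)-2-acetoxy-3,6-diethynyl-5-hydroxy-3-methyl-4-(prop-1-en-2-yl)cyclohexyl (2Z)-2-methylbut-2-enoate | O[C@H]1[C@H](C#C)[C@@H](OC(=O)/C(C)=C\C)[C@H](OC(C)=O)[C@@](C)(C#C)[C@@H]1C(=C)C
A3 | direct plan | (3aS,4R,5R,6R,7S,7aR)-5-acetoxy-6-ethynyl-6-methyl-3-methylidene-2-oxo-7-(prop-1-en-2-yl)octahydro-1-benzofuran-4-yl (2Z)-2-methylbut-2-enoate | C=C1C(=O)O[C@H]2[C@H]1[C@@H](OC(=O)/C(C)=C\C)[C@H](OC(C)=O)[C@@](C)(C#C)[C@@H]2C(=C)C
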